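**Plan**

1. Cuts (eudesmane numbering: ring A = C1–C5 and C10, ring B = C5–C10, C15 = methyl on C4, C14 = methyl on C10, C11 = carbinol carbon on C7): first C3–C4, which opens ring A; then C4=C15 back to an ester C4=O, the ester bond C4–O(aryl), C4–C5, C2–C3 and C10–C1.
2. Enabling feature: C4 of ring A is fully substituted, carries the ether oxygen and the methyl C15, and is bonded to C5 of ring B. It is therefore read as the inner carbon of a 1-aryloxyvinyl group, that is, as the carbonyl carbon of an aryl ester of honokiol; hydrogen-atom transfer to C15 turns it into a tertiary α-aryloxy radical that closes ring A at C3.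
3. Forward order: ring B is the ring of (+)-dihydrocarvone. The C1–C2 arm (phenylsulfonyl helper on C2) is added at C10, C4 at C5 and C3 at C2; honokiol is acylated; C15 comes by ester methylenation; ring A closes last; the sulfone and two silyl groups are then removed.
4. Stereochemistry: C7 from dihydrocarvone; C10 from the Michael addition of a chiral imine; C5 from axial protonation (C4 substituent equatorial); C4 in the ring closure. The trans ring fusion follows from the two equatorial arms on ring B.

Key step: step 13

Assumption: triisopropylsilyl chloride silylates honokiol mainly at the 4′-OH (less hindered, para to the biaryl bond); the minor 2-O-silyl isomer is removed by chromatography.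
Remark: α/β follow terpene usage (β = face of the C10 methyl). Commercial (+)-dihydrocarvone holds both C2 epimers; C2 is planar in the enamine of step 2.

**Route**

Step 1
Reactants: 1 (+)-dihydrocarvone; 2 (R)-1-phenylethylamine
Product: 3 (R)-N-[(5R)-2-methyl-5-(prop-1-en-2-yl)cyclohexylidene]-1-phenylethanamine
Conditions: TsOH·H2O (cat.), toluene, reflux, Dean–Stark trap
Reagents that add atoms: none
Why: Acid-catalysed condensation with azeotropic removal of water gives the ketimine (imine formation); C2 of 1 becomes labile through imine–enamine tautomerism, so both C2 epimers converge, and the isopropenyl-bearing centre (later C7) is untouched.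

Step 2
Reactants: 3 imine; 4 phenyl vinyl sulfone
Product: 6 (2S,5R)-2-methyl-2-[2-(phenylsulfonyl)ethyl]-5-(prop-1-en-2-yl)cyclohexan-1-one, via Michael adduct imine 5 (not isolated)
Conditions: THF, 50 °C; then 20% aq AcOH, rt
Reagents that add atoms: water, O
Why: The more substituted secondary enamine tautomer of the chiral imine adds to the vinyl sulfone (Michael addition through a chair-like aza-ene transition state) on the face anti to the phenyl group of the auxiliary, which sets the quaternary C10 with the C1–C2 arm trans to the isopropenyl group, and aqueous acetic acid then hydrolyses the imine and returns the amine.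

Step 3
Reactants: 6 keto sulfone
Product: 7 (2S,5R)-5-(2-hydroxypropan-2-yl)-2-methyl-2-[2-(phenylsulfonyl)ethyl]cyclohexan-1-one
Conditions: Co(acac)2 (cat.), PhSiH3, O2 (1 atm), THF/i-PrOH, rt
Reagents that add atoms: dioxygen, O=O
Why: Mukaiyama hydration (cobalt-hydride hydrogen-atom transfer to the 1,1-disubstituted alkene, capture of the tertiary radical by O2 and reduction by the silane) should give the Markovnikov tertiary alcohol at C11 without touching the ketone or the sulfone; no stereocentre is formed.

Step 4
Reactants: 7 hydroxy keto sulfone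
Product: 8 (2S,5R)-2-methyl-2-[2-(phenylsulfonyl)ethyl]-5-[2-(triethylsilyloxy)propan-2-yl]cyclohexan-1-one
Conditions: Et3SiOTf, 2,6-lutidine, CH2Cl2, −78 °C
Reagents that add atoms: triethylsilyl trifluoromethanesulfonate, CC[Si](CC)(CC)OS(=O)(=O)C(F)(F)F
Why: A silyl triflate with a hindered pyridine base silylates the tertiary alcohol (silyl ether protection), which keeps the C11 oxygen from adding to the C4 carbonyl groups that later sit cis-1,3 to it on ring B.

Step 5
Reactants: 8 silyl ether ketone
Product: 9 methyl enol ether (C=O of 8 replaced by C=CH–OMe; E/Z mixture)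
Conditions: MeOCH2PPh3Cl, KN(SiMe3)2, THF, 0 °C to 50 °C
Reagents that add atoms: (methoxymethyl)triphenylphosphonium chloride, COC[P+](c1ccccc1)(c1ccccc1)c1ccccc1.[Cl-]
Why: Wittig olefination with the methoxymethylene ylide adds C4 to the hindered ketone as a methyl enol ether (one-carbon homologation), the sulfone α-protons being too weakly acidic to quench the ylide; the alkene geometry is irrelevant.

Step 6
Reactants: 9 methyl enol ether
Product: 11 Mannich base (CH2NMe2 on the sulfonyl carbon of 9; both epimers at that carbon), via α-lithio sulfone 10 (not isolated)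
Conditions: LiN(iPr)2, THF, −78 °C; then CH2=NMe2+ I−, −78 °C to 0 °C
Reagents that add atoms: N,N-dimethylmethyleneiminium iodide, C=[N+](C)C.[I-]
Why: Deprotonation α to the sulfone (the only acidic C–H once the ketone is an enol ether) and Mannich-type alkylation of the carbanion attach C3 as a CH2NMe2 group, a latent C2=C3 double bond that is inert up to step 11; the new C2 centre forms unselectively and is later erased.

Step 7
Reactants: 11 Mannich base
Product: 12 (1R,2S,5R)-2-[3-(dimethylamino)-2-(phenylsulfonyl)propyl]-2-methyl-5-[2-(triethylsilyloxy)propan-2-yl]cyclohexane-1-carbaldehyde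
Conditions: 1 M aq HCl, THF, 0 °C; NaHCO3 work-up
Reagents that add atoms: water, O
Why: Acid hydrolysis of the enol ether protonates C5 and frees the aldehyde; axial protonation from the α face (the equatorial trajectory is shielded by the axial C10 methyl on the neighbouring carbon) should set C5 with the formyl group equatorial and trans to the C1 arm, which is also the more stable epimer, and the brief cold acid should spare the tertiary silyl ether.

Step 8
Reactants: 12 aldehyde
Product: 13 (1R,2S,5R)-2-[3-(dimethylamino)-2-(phenylsulfonyl)propyl]-2-methyl-5-[2-(triethylsilyloxy)propan-2-yl]cyclohexane-1-carboxylic acid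
Conditions: NaClO2, NaH2PO4, 2-methylbut-2-ene, t-BuOH/H2O, rt
Reagents that add atoms: sodium chlorite, [Na+].[O-]Cl=O
Why: Pinnick oxidation converts the aldehyde into the acid under buffered conditions that should neither epimerise C5 nor oxidise the protonated amine.

Step 9
Reactants: 14 honokiol
Product: 15 3′,5-diallyl-4′-(triisopropylsilyloxy)biphenyl-2-ol
Conditions: i-Pr3SiCl (1 equiv), imidazole, CH2Cl2/DMF, −20 °C to 0 °C
Reagents that add atoms: triisopropylsilyl chloride, CC(C)[Si](Cl)(C(C)C)C(C)C
Why: Silylation with a bulky silyl chloride and imidazole should occur mainly at the 4′-OH, which is less hindered than the 2-OH beside the biaryl bond, and leaves the 2-OH free for acylation.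

Step 10
Reactants: 13 acid; 15 silylated honokiol
Product: 16 aryl ester of 13 with the 2-OH of 15
Conditions: EDC·HCl, DMAP, CH2Cl2, 0 °C to rt
Reagents that add atoms: none
Why: Carbodiimide coupling with DMAP (Steglich esterification) acylates the hindered 2-OH, so the C4–O bond of the final tertiary ether is made as an ester bond, where steric hindrance is no obstacle.

Step 11
Reactants: 16 aryl ester
Product: 17 aryl enol ether (ester C=O of 16 replaced by C=CH2)
Conditions: Cp2TiMe2, toluene/THF, 70 °C, dark; filtration through basic alumina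
Reagents that add atoms: dimethyltitanocene, C[Ti](C)(C1C=CC=C1)C1C=CC=C1
Why: Petasis methylenation (Cp2Ti=CH2 formed by heating Cp2TiMe2) converts the aryl ester carbonyl into the 1-aryloxyvinyl group and so brings in C15, while sulfone, amine, silyl ethers and allyl groups should not react.

Step 12
Reactants: 17 aryl enol ether
Product: 19 enol ether bearing the 2-(phenylsulfonyl)prop-2-en-1-yl arm on C10, via trimethylammonium iodide 18 (not isolated)
Conditions: MeI, MeCN, rt; then aq NaHCO3, CH2Cl2, rt
Reagents that add atoms: none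
Why: Quaternisation of the amine and E1cB (Hofmann-type) elimination of trimethylamine from the β-ammonio sulfone under mild base unmask the α-methylene sulfone (C2=C3) without harming the acid-labile aryl enol ether.

Step 13
Reactants: 19 enol ether vinyl sulfone
Product: 20 4α-aryloxy-2-(phenylsulfonyl)eudesmane bis-silyl ether (trans-decalin; both C2 epimers)
Conditions: Fe(acac)3 (0.5 equiv), PhSiH3, degassed EtOH/THF, 60 °C, high dilution
Reagents that add atoms: none
Why: The iron hydride formed from Fe(acac)3 and PhSiH3 transfers a hydrogen atom to the terminal carbon C15 of the 1-aryloxyvinyl group, which makes C15 the methyl group and C4 a tertiary α-aryloxy radical; this nucleophilic radical adds to the unsubstituted terminus C3 of the 2-(phenylsulfonyl)allyl arm, and the α-sulfonyl radical at C2 is reduced by divalent iron and protonated by ethanol to give both C2 epimers, a centre erased in step 14. The closest known reaction type is the iron-hydride reductive coupling of heteroatom-substituted donor olefins with Michael acceptors (a hydrogen-atom-transfer Giese reaction), used here within one molecule. Ring A closes in the 6-endo-trig mode, because the 5-exo alternative would need attack at the substituted α-carbon of the vinyl sulfone, against the polarity of the acceptor. C1 (on C10) and the radical carbon (on C5) are both equatorial on the chair of ring B, so the chair-like transition state can only give the trans ring fusion, and C5, C7 and C10 are untouched. At C4 the step needs the aryloxy group pseudo-equatorial (α, eclipsing C5–H): an axial aryloxy group has only one rotamer free of syn-pentane contacts with C6 and the C10 methyl, and that rotamer holds the 2-arylphenyl ring on the β face over C3 beside the phenylsulfonyl group, whereas the equatorial group can turn its aryl ring to the open α side; this is opposed by the 1,3-diaxial contact of C15 with C14, so it is the least secure selectivity of the route. The step also needs hydrogen-atom transfer to the electron-rich 1,1-disubstituted enol ether in preference to the two monosubstituted allyl groups, which the greater reactivity of the enol ether, the stability of the tertiary α-oxy radical and high dilution should secure.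

Step 14
Reactants: 20 decalin sulfone
Product: 21 11-O-triethylsilyl-4′-O-triisopropylsilyl ether of the target
Conditions: Na(Hg) (6%), Na2HPO4, MeOH/THF, −20 °C to 0 °C
Reagents that add atoms: none
Why: Single-electron reduction by Na(Hg) in buffered methanol cleaves the C2–S bond (reductive desulfonylation), which removes the activating group and the C2 stereocentre, while allyl groups, silyl ethers and the aryl ether should not be reduced.

Step 15
Reactants: 21 bis-silyl ether
Product: 22 target, (4R,5R,7R,10R)-4-(3′,5-diallyl-4′-hydroxybiphenyl-2-yloxy)eudesman-11-ol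
Conditions: Bu4NF, THF, rt to 45 °C
Reagents that add atoms: none
Why: Fluoride cleaves the aryl triisopropylsilyl ether and, on warming, the tertiary triethylsilyl ether (desilylation), and the tertiary alkyl aryl ether is stable to these basic conditions.

**Compound list**

1 | (+)-dihydrocarvone, (2R,5R)-2-methyl-5-(prop-1-en-2-yl)cyclohexan-1-one | C[C@@H]1CC[C@@H](C(C)=C)CC1=O | starting material
2 | (R)-1-phenylethylamine | C[C@@H](N)c1ccccc1 | starting material
3 | (R)-N-[(5R)-2-methyl-5-(prop-1-en-2-yl)cyclohexylidene]-1-phenylethanamine (C2 epimers) | CC1CC[C@@H](C(C)=C)CC1=N[C@H](C)c1ccccc1 | intermediate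
4 | phenyl vinyl sulfone | C=CS(=O)(=O)c1ccccc1 | starting material
5 | Michael adduct imine, (R)-N-{(2S,5R)-2-methyl-2-[2-(phenylsulfonyl)ethyl]-5-(prop-1-en-2-yl)cyclohexylidene}-1-phenylethanamine | C[C@@]1(CCS(=O)(=O)c2ccccc2)CC[C@@H](C(C)=C)CC1=N[C@H](C)c1ccccc1 | intermediate
6 | (2S,5R)-2-methyl-2-[2-(phenylsulfonyl)ethyl]-5-(prop-1-en-2-yl)cyclohexan-1-one | C[C@@]1(CCS(=O)(=O)c2ccccc2)CC[C@@H](C(C)=C)CC1=O | intermediate
7 | (2S,5R)-5-(2-hydroxypropan-2-yl)-2-methyl-2-[2-(phenylsulfonyl)ethyl]cyclohexan-1-one | C[C@@]1(CCS(=O)(=O)c2ccccc2)CC[C@@H](C(C)(C)O)CC1=O | intermediate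
8 | (2S,5R)-2-methyl-2-[2-(phenylsulfonyl)ethyl]-5-[2-(triethylsilyloxy)propan-2-yl]cyclohexan-1-one | C[C@@]1(CCS(=O)(=O)c2ccccc2)CC[C@@H](C(C)(C)O[Si](CC)(CC)CC)CC1=O | intermediate
9 | methyl enol ether of 8 (C=O replaced by C=CH–OMe; E/Z mixture) | C[C@@]1(CCS(=O)(=O)c2ccccc2)CC[C@@H](C(C)(C)O[Si](CC)(CC)CC)CC1=COC | intermediate
10 | α-lithio sulfone of 9 | C[C@@]1(CC([Li])S(=O)(=O)c2ccccc2)CC[C@@H](C(C)(C)O[Si](CC)(CC)CC)CC1=COC | intermediate
11 | Mannich base (CH2NMe2 on the sulfonyl carbon of 9; both epimers there) | C[C@@]1(CC(CN(C)C)S(=O)(=O)c2ccccc2)CC[C@@H](C(C)(C)O[Si](CC)(CC)CC)CC1=COC | intermediate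
12 | (1R,2S,5R)-2-[3-(dimethylamino)-2-(phenylsulfonyl)propyl]-2-methyl-5-[2-(triethylsilyloxy)propan-2-yl]cyclohexane-1-carbaldehyde | C[C@@]1(CC(CN(C)C)S(=O)(=O)c2ccccc2)CC[C@@H](C(C)(C)O[Si](CC)(CC)CC)C[C@H]1C=O | intermediate
13 | (1R,2S,5R)-2-[3-(dimethylamino)-2-(phenylsulfonyl)propyl]-2-methyl-5-[2-(triethylsilyloxy)propan-2-yl]cyclohexane-1-carboxylic acid | C[C@@]1(CC(CN(C)C)S(=O)(=O)c2ccccc2)CC[C@@H](C(C)(C)O[Si](CC)(CC)CC)C[C@H]1C(=O)O | intermediate
14 | honokiol, 3′,5-diallylbiphenyl-2,4′-diol | C=CCc1ccc(O)c(-c2ccc(O)c(CC=C)c2)c1 | starting material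
15 | 3′,5-diallyl-4′-(triisopropylsilyloxy)biphenyl-2-ol | C=CCc1ccc(O)c(-c2ccc(O[Si](C(C)C)(C(C)C)C(C)C)c(CC=C)c2)c1 | intermediate
16 | aryl ester of acid 13 with the 2-OH of 15 | C[C@@]1(CC(CN(C)C)S(=O)(=O)c2ccccc2)CC[C@@H](C(C)(C)O[Si](CC)(CC)CC)C[C@H]1C(=O)Oc1ccc(CC=C)cc1-c1ccc(O[Si](C(C)C)(C(C)C)C(C)C)c(CC=C)c1 | intermediate
17 | aryl enol ether (1-aryloxyvinyl group on C5; ester C=O of 16 replaced by C=CH2) | C[C@@]1(CC(CN(C)C)S(=O)(=O)c2ccccc2)CC[C@@H](C(C)(C)O[Si](CC)(CC)CC)C[C@H]1C(=C)Oc1ccc(CC=C)cc1-c1ccc(O[Si](C(C)C)(C(C)C)C(C)C)c(CC=C)c1 | intermediate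
18 | trimethylammonium iodide of 17 | C[C@@]1(CC(C[N+](C)(C)C)S(=O)(=O)c2ccccc2)CC[C@@H](C(C)(C)O[Si](CC)(CC)CC)C[C@H]1C(=C)Oc1ccc(CC=C)cc1-c1ccc(O[Si](C(C)C)(C(C)C)C(C)C)c(CC=C)c1.[I-] | intermediate
19 | aryl enol ether with the 2-(phenylsulfonyl)prop-2-en-1-yl arm on C10 | C[C@@]1(CC(=C)S(=O)(=O)c2ccccc2)CC[C@@H](C(C)(C)O[Si](CC)(CC)CC)C[C@H]1C(=C)Oc1ccc(CC=C)cc1-c1ccc(O[Si](C(C)C)(C(C)C)C(C)C)c(CC=C)c1 | intermediate
20 | 4α-aryloxy-2-(phenylsulfonyl)-4β,10β-dimethyl-5α-H-eudesmane with 11-OSiEt3 and 4′-OSi(i-Pr)3 (both C2 epimers) | C=CCc1ccc(O[C@]2(C)CC(S(=O)(=O)c4ccccc4)C[C@]3(C)CC[C@@H](C(C)(C)O[Si](CC)(CC)CC)C[C@H]32)c(-c2ccc(O[Si](C(C)C)(C(C)C)C(C)C)c(CC=C)c2)c1 | intermediate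
21 | 11-O-triethylsilyl-4′-O-triisopropylsilyl ether of the target | C=CCc1ccc(O[C@]2(C)CCC[C@]3(C)CC[C@@H](C(C)(C)O[Si](CC)(CC)CC)C[C@H]32)c(-c2ccc(O[Si](C(C)C)(C(C)C)C(C)C)c(CC=C)c2)c1 | intermediate
22 | target, (4R,5R,7R,10R)-4-(3′,5-diallyl-4′-hydroxybiphenyl-2-yloxy)eudesman-11-ol | C=CCc1ccc(O[C@]2(C)CCC[C@]3(C)CC[C@@H](C(C)(C)O)C[C@H]32)c(-c2ccc(O)c(CC=C)c2)c1 | target

**Step count and risks**

Total: 15 steps. Longest linear sequence: 14 steps (steps 1–8 and 10–15).

Step 13. What may go wrong: low facial selectivity at C4, with the aryloxy group taking the axial β position, and competing hydrogen-atom transfer to the allyl groups. The fallback sets out from aldehyde 12 and returns at 20; it forms the C4–O bond last, on a C4 centre that already lies in ring A. Homologation of 12 with the Ohira–Bestmann reagent (K2CO3, MeOH) would give the terminal alkyne F1. N-Methylation with MeI to the trimethylammonium iodide F2 (not isolated) and elimination with NaHCO3 would give the enyne sulfone F3. Bu3SnH and AIBN in benzene at 80 °C would add a stannyl radical to the alkyne terminus, and the vinyl radical at C4 would close ring A by 6-endo attack on C3 to give the vinylstannane F4. CF3CO2H would remove tin and give the 4(15)-alkene F5. Addition of phenol 15 to F5 with catalytic CF3SO3H in CH2Cl2 at −78 °C (the way tert-butyl aryl ethers are made from isobutene) would then give 20; the C4 cation is open only on the α face, opposite the axial C10 methyl.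

Step 11. What may go wrong: incomplete methylenation of the hindered aryl ester and hydrolysis of the acid-labile aryl enol ether during isolation. The fallback sets out from aldehyde 12 and returns at 17. MeMgBr would give the secondary alcohol F6, and Dess–Martin periodinane the methyl ketone F7. KN(SiMe3)2 and PhNTf2 at −78 °C would give the terminal enol triflate F8 by kinetic deprotonation of the methyl group. C–O coupling of F8 with phenol 15 under Pd2(dba)3, a bulky di-tert-butyl(biaryl)phosphine and K3PO4 in toluene would give 17.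

Step 7. What may go wrong: low facial selectivity in the protonation at C5, or drift of the aldehyde toward the axial epimer. The fallback sets out from ketone 8 and returns at 12; it delivers the C5 hydrogen by hydroboration instead of protonation. Ph3P=CH2 would give the exocyclic methylene compound F9. LiN(iPr)2 would give the α-lithio sulfone F10 (not isolated) and CH2=NMe2+ I− the Mannich base F11. 9-BBN, approaching the α face, would give the alkylborane F12 (not isolated) and Me3NO the primary alcohol F13 with the CH2OH group equatorial. Dess–Martin oxidation of F13 would give 12.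

**Further compounds**

F1 | step 13 | terminal alkyne (formyl group of 12 replaced by ethynyl) | C[C@@]1(CC(CN(C)C)S(=O)(=O)c2ccccc2)CC[C@@H](C(C)(C)O[Si](CC)(CC)CC)C[C@H]1C#C
F2 | step 13 | trimethylammonium iodide of F1 | C[C@@]1(CC(C[N+](C)(C)C)S(=O)(=O)c2ccccc2)CC[C@@H](C(C)(C)O[Si](CC)(CC)CC)C[C@H]1C#C.[I-]
F3 | step 13 | enyne sulfone (ethynyl on C5; 2-(phenylsulfonyl)prop-2-en-1-yl on C10) | C[C@@]1(CC(=C)S(=O)(=O)c2ccccc2)CC[C@@H](C(C)(C)O[Si](CC)(CC)CC)C[C@H]1C#C
F4 | step 13 | vinylstannane, 15-(tributylstannyl)-2-(phenylsulfonyl)eudesm-4(15)-ene 11-triethylsilyl ether | C[C@@]1(CC(S(=O)(=O)c3ccccc3)CC2=C[Sn](CCCC)(CCCC)CCCC)CC[C@@H](C(C)(C)O[Si](CC)(CC)CC)C[C@H]12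
F5 | step 13 | 2-(phenylsulfonyl)eudesm-4(15)-ene 11-triethylsilyl ether | C[C@@]1(CC(S(=O)(=O)c3ccccc3)CC2=C)CC[C@@H](C(C)(C)O[Si](CC)(CC)CC)C[C@H]12
F6 | step 11 | secondary alcohol (formyl group of 12 replaced by 1-hydroxyethyl; carbinol epimers) | C[C@@]1(CC(CN(C)C)S(=O)(=O)c2ccccc2)CC[C@@H](C(C)(C)O[Si](CC)(CC)CC)C[C@H]1C(C)O
F7 | step 11 | methyl ketone (acetyl on C5) | C[C@@]1(CC(CN(C)C)S(=O)(=O)c2ccccc2)CC[C@@H](C(C)(C)O[Si](CC)(CC)CC)C[C@H]1C(C)=O
F8 | step 11 | enol triflate (1-(trifluoromethylsulfonyloxy)vinyl on C5) | C[C@@]1(CC(CN(C)C)S(=O)(=O)c2ccccc2)CC[C@@H](C(C)(C)O[Si](CC)(CC)CC)C[C@H]1C(=C)OS(=O)(=O)C(F)(F)F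
F9 | step 7 | exocyclic methylene compound (C=O of 8 replaced by C=CH2) | C[C@@]1(CCS(=O)(=O)c2ccccc2)CC[C@@H](C(C)(C)O[Si](CC)(CC)CC)CC1=C
F10 | step 7 | α-lithio sulfone of F9 | C[C@@]1(CC([Li])S(=O)(=O)c2ccccc2)CC[C@@H](C(C)(C)O[Si](CC)(CC)CC)CC1=C
F11 | step 7 | Mannich base of F9 (CH2NMe2 on the sulfonyl carbon) | C[C@@]1(CC(CN(C)C)S(=O)(=O)c2ccccc2)CC[C@@H](C(C)(C)O[Si](CC)(CC)CC)CC1=C
F12 | step 7 | B-alkyl-9-borabicyclo[3.3.1]nonane from F11 (boron on the new CH2 at C5) | C[C@@]1(CC(CN(C)C)S(=O)(=O)c2ccccc2)CC[C@@H](C(C)(C)O[Si](CC)(CC)CC)C[C@H]1CB1C2CCCC1CCC2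
F13 | step 7 | primary alcohol (hydroxymethyl on C5, equatorial) | C[C@@]1(CC(CN(C)C)S(=O)(=O)c2ccccc2)CC[C@@H](C(C)(C)O[Si](CC)(CC)CC)C[C@H]1CO
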